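## Retrosynthetic overview

- Aryl–C(vinyl) bond: Negishi coupling of an unprotected ortho-zincated phenoxide (from 6-bromo-2,4-dimethoxy-3-methylphenol) with the enol triflate of an α-angeloyloxy methyl ketone.
- Enol triflate: kinetic enolisation of (S)-3-angeloyloxy-sulcatone at its methyl group.
- Key disconnection, C3–O: sulcatone plus diangeloyl peroxide by enantioselective enamine α-acyloxylation. This sets the only stereocentre and installs the angelate with its Z-olefin untouched.
- Bromophenol from 2,4-dimethoxy-3-methylbenzaldehyde by Dakin oxidation and ortho-bromination; the peroxide from angelic acid.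
- No ring is formed: the benzene ring is bought intact, and no protecting groups are used.

Assumption: the epi-quinine-derived amine in step 4 is taken to give the (S)-ester; if analysis shows (R), the pseudo-enantiomeric epi-quinidine-derived amine is used with nothing else changed.

## Route

Step 1
Reactants: 1 2,4-dimethoxy-3-methylbenzaldehyde
Product: 3 2,4-dimethoxy-3-methylphenol, via aryl formate 2 (not isolated)
Conditions: 30% aq H2O2 (1.3 equiv), H2SO4 (cat.), MeOH, rt
Reagents that add atoms: hydrogen peroxide, OO
Why: Dakin oxidation (acid-catalysed Baeyer–Villiger-type aryl migration, favoured by the ortho- and para-methoxy groups) gives the formate, which is methanolysed in the same pot; no stereocentre is involved.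

Step 2
Reactants: 3 2,4-dimethoxy-3-methylphenol
Product: 4 6-bromo-2,4-dimethoxy-3-methylphenol
Conditions: NBS (1.0 equiv), i-Pr2NH (10 mol %), CH2Cl2, −20 → 0 °C
Reagents that add atoms: N-bromosuccinimide, O=C1CCC(=O)N1Br
Why: Amine-mediated ortho-bromination of a phenol (electrophilic aromatic substitution through the hydrogen-bonded phenol/N-bromoamine pair): the para position is blocked by OMe and C6 is the only free position ortho to OH, so bromine should go there in preference to C5.

Step 3
Reactants: 5 angelic acid, (Z)-2-methylbut-2-enoic acid (2 equiv)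
Product: 8 diangeloyl peroxide, via O-angeloyl isourea 6 (not isolated), via peroxyangelic acid 7 (not isolated)
Conditions: DCC (2 equiv), 50% aq H2O2 (1 equiv), CH2Cl2, −10 → 0 °C, dark; filter, use as a titrated solution
Reagents that add atoms: hydrogen peroxide, OO
Why: Carbodiimide-mediated acylation of hydrogen peroxide (Greene–Kazan diacyl peroxide synthesis) runs through the O-acylisourea and the peracid at ≤0 °C with no nucleophilic acyl-transfer catalyst, so the Z-olefin of the angeloyl group should not isomerise.

Step 4
Reactants: 9 sulcatone, 6-methylhept-5-en-2-one (2 equiv); 8 diangeloyl peroxide (1 equiv)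
Product: 10 (S)-6-methyl-2-oxohept-5-en-3-yl (Z)-2-methylbut-2-enoate
Conditions: 9-amino-9-deoxy-epi-quinine (10 mol %), Cl3CCO2H (20 mol %), BHT (10 mol %), 1,4-dioxane, 25 °C, dark, 24–48 h
Reagents that add atoms: none
Why: Proposed new method: the chiral primary amine condenses with the methyl ketone and, as with linear 2-alkanones under primary-amine catalysis, should tautomerise mainly to the more substituted internal (Z) enamine, whose C3 attacks the O–O σ* of the peroxide held by hydrogen bonding to the protonated quinuclidine on one enamine face, expelling angelate and giving an α-acyloxy iminium that hydrolyses to (S)-10; the angeloyl carbonyl is never activated, so the Z-olefin is not at risk, and the prenyl alkene is inert to a diacyl peroxide; the closest known reaction is the cinchona-primary-amine-catalysed α-benzoyloxylation of cyclic ketones with dibenzoyl peroxide (enamine catalysis), which has not been shown for the internal α-carbon of an acyclic methyl ketone or with an α,β-unsaturated diacyl peroxide.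

Step 5
Reactants: 10 (S)-6-methyl-2-oxohept-5-en-3-yl (Z)-2-methylbut-2-enoate
Product: 12 (S)-6-methyl-2-(trifluoromethylsulfonyloxy)hepta-1,5-dien-3-yl (Z)-2-methylbut-2-enoate, via potassium enolate 11 (not isolated)
Conditions: PhNTf2 (1.2 equiv), then KHMDS (1.1 equiv, slow addition), THF, −78 °C; aq NH4Cl at −78 °C
Reagents that add atoms: N-phenylbis(trifluoromethanesulfonimide), O=S(=O)(N(c1ccccc1)S(=O)(=O)C(F)(F)F)C(F)(F)F
Why: Kinetic enolate O-triflation: the hindered amide base should remove a proton from the unhindered CH3 group faster than the tertiary C3–H, and the enolate is sulfonylated as it forms (internal quench), so it cannot equilibrate, attack the ester or epimerise C3.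

Step 6
Reactants: 4 6-bromo-2,4-dimethoxy-3-methylphenol (1.0 equiv); 12 (S)-6-methyl-2-(trifluoromethylsulfonyloxy)hepta-1,5-dien-3-yl (Z)-2-methylbut-2-enoate (1.05 equiv)
Product: 15 (S)-2-(2-hydroxy-3,5-dimethoxy-4-methylphenyl)-6-methylhepta-1,5-dien-3-yl (Z)-2-methylbut-2-enoate, via dilithio phenoxide 13 (not isolated), via arylzinc chloride 14 (not isolated)
Conditions: n-BuLi (2.05 equiv), THF, −78 °C; ZnCl2 (1.1 equiv), −78 → 0 °C; then 12, Pd(OAc)2 (2 mol %), SPhos (4 mol %), 0 °C → rt; aq NH4Cl
Reagents that add atoms: none
Why: Negishi cross-coupling: Br/Li exchange on the lithium phenoxide and transmetalation to zinc give a base-free aryl nucleophile that couples with the alkenyl triflate at ≤25 °C; oxidative addition of Pd(0) into the C(sp2)–OTf bond is expected to be much faster than ionisation of the hindered allylic angelate, so the ester, its Z-olefin and the C3 configuration are carried through unchanged.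

## Compound list

1 | 2,4-dimethoxy-3-methylbenzaldehyde | O=Cc1ccc(OC)c(C)c1OC | starting material
2 | 2,4-dimethoxy-3-methylphenyl formate | O=COc1ccc(OC)c(C)c1OC | intermediate
3 | 2,4-dimethoxy-3-methylphenol | Oc1ccc(OC)c(C)c1OC | intermediate
4 | 6-bromo-2,4-dimethoxy-3-methylphenol | Oc1c(Br)cc(OC)c(C)c1OC | intermediate
5 | angelic acid, (Z)-2-methylbut-2-enoic acid | C/C=C(/C)C(=O)O | starting material
6 | O-[(Z)-2-methylbut-2-enoyl]-N,N'-dicyclohexylisourea | C/C=C(/C)C(=O)OC(=NC1CCCCC1)NC1CCCCC1 | intermediate
7 | peroxyangelic acid, (Z)-2-methylbut-2-eneperoxoic acid | C/C=C(/C)C(=O)OO | intermediate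
8 | diangeloyl peroxide, bis[(Z)-2-methylbut-2-enoyl] peroxide | C/C=C(/C)C(=O)OOC(=O)/C(C)=C\C | intermediate
9 | sulcatone, 6-methylhept-5-en-2-one | CC(=O)CCC=C(C)C | starting material
10 | (S)-6-methyl-2-oxohept-5-en-3-yl (Z)-2-methylbut-2-enoate | CC(=O)[C@H](CC=C(C)C)OC(=O)/C(C)=C\C | intermediate
11 | potassium (S)-3-[(Z)-2-methylbut-2-enoyloxy]-6-methylhepta-1,5-dien-2-olate | C=C([O-])[C@H](CC=C(C)C)OC(=O)/C(C)=C\C.[K+] | intermediate
12 | (S)-6-methyl-2-(trifluoromethylsulfonyloxy)hepta-1,5-dien-3-yl (Z)-2-methylbut-2-enoate | C=C(OS(=O)(=O)C(F)(F)F)[C@H](CC=C(C)C)OC(=O)/C(C)=C\C | intermediate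
13 | lithium 2-lithio-4,6-dimethoxy-5-methylphenoxide (C-lithiated at the former C–Br carbon) | [Li]Oc1c([Li])cc(OC)c(C)c1OC | intermediate
14 | lithium 2-(chlorozincio)-4,6-dimethoxy-5-methylphenoxide | [Li]Oc1c([Zn]Cl)cc(OC)c(C)c1OC | intermediate
15 | (S)-2-(2-hydroxy-3,5-dimethoxy-4-methylphenyl)-6-methylhepta-1,5-dien-3-yl (Z)-2-methylbut-2-enoate | C=C(c1cc(OC)c(C)c(OC)c1O)[C@H](CC=C(C)C)OC(=O)/C(C)=C\C | target

## Step count and risks

Total steps: 6. Longest linear sequence: 4 (5 → 8 → 10 → 12 → 15); the arene branch is 2 steps before the coupling.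

The three steps most likely to fail:

**Step 4 (the proposed new reaction).** The risks are attack at C1 instead of C3, modest ee from an acyclic enamine, and oxidation of the amine catalyst by the peroxide. The fallback uses known chemistry, sets out from sulcatone 9 and comes back at 10. L-Proline-catalysed α-aminoxylation with nitrosobenzene (DMSO, rt) gives (R)-6-methyl-3-(phenylaminooxy)hept-5-en-2-one F1. CuSO4 (cat.) in MeOH cleaves the N–O bond to (R)-3-hydroxy-6-methylhept-5-en-2-one F2. Mitsunobu esterification with angelic acid 5 (PPh3, DIAD, toluene, 0 °C) inverts C3 and gives 10; the carboxylate acts as the nucleophile, so the Z-olefin is again not at risk.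

**Step 5.** The risks are enolisation at the more acidic C3–H (loss of material or ee), enolate attack on the angelate, and expulsion of angelate. The fallback sets out from sulcatone 9, runs through the hydroxy ketone F2 of the fallback above, and comes back at 12. TBSCl/imidazole (DMF) gives (R)-3-(tert-butyldimethylsilyloxy)-6-methylhept-5-en-2-one F3, so the enolate chemistry is done on a robust silyl ether. LDA then Comins' reagent (THF, −78 °C) gives (R)-3-(tert-butyldimethylsilyloxy)-6-methylhepta-1,5-dien-2-yl triflate F4. HF·pyridine (THF, 0 °C) gives (R)-3-hydroxy-6-methylhepta-1,5-dien-2-yl triflate F5. Mitsunobu esterification with angelic acid 5 (inversion) gives 12.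

**Step 6.** The risks are Pd(0) ionisation of the allylic angelate in the product, leading to racemisation or closure of the ortho-phenoxide onto the π-allyl to a 3-methylene-2,3-dihydrobenzofuran, and β-acyloxy elimination from the alkenyl-palladium intermediate. The fallback moves the aryl–vinyl coupling ahead of ester formation. It sets out from sulcatone 9 (through the silyloxy enol triflate F4 of the fallback above) and from arylzinc 14 (made from 4), and comes back at 15. Negishi coupling of 14 with F4 gives (R)-2-[3-(tert-butyldimethylsilyloxy)-6-methylhepta-1,5-dien-2-yl]-4,6-dimethoxy-5-methylphenol F6, which has no ionisable allylic ester. TBAF (THF, 0 °C) gives (R)-2-(3-hydroxy-6-methylhepta-1,5-dien-2-yl)-4,6-dimethoxy-5-methylphenol F7. Mitsunobu esterification with excess angelic acid 5 (PPh3, DIAD, inversion) gives 15; the far more acidic carboxylic acid should out-compete the neutral phenol as nucleophile.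

## Further compounds

F1 | step 4 | (R)-6-methyl-3-(phenylaminooxy)hept-5-en-2-one | CC(=O)[C@@H](CC=C(C)C)ONc1ccccc1
F2 | step 4 | (R)-3-hydroxy-6-methylhept-5-en-2-one | CC(=O)[C@@H](CC=C(C)C)O
F3 | step 5 | (R)-3-(tert-butyldimethylsilyloxy)-6-methylhept-5-en-2-one | CC(=O)[C@@H](CC=C(C)C)O[Si](C)(C)C(C)(C)C
F4 | step 5 | (R)-3-(tert-butyldimethylsilyloxy)-6-methylhepta-1,5-dien-2-yl trifluoromethanesulfonate | C=C(OS(=O)(=O)C(F)(F)F)[C@@H](CC=C(C)C)O[Si](C)(C)C(C)(C)C
F5 | step 5 | (R)-3-hydroxy-6-methylhepta-1,5-dien-2-yl trifluoromethanesulfonate | C=C(OS(=O)(=O)C(F)(F)F)[C@@H](CC=C(C)C)O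
F6 | step 6 | (R)-2-[3-(tert-butyldimethylsilyloxy)-6-methylhepta-1,5-dien-2-yl]-4,6-dimethoxy-5-methylphenol | C=C(c1cc(OC)c(C)c(OC)c1O)[C@@H](CC=C(C)C)O[Si](C)(C)C(C)(C)C
F7 | step 6 | (R)-2-(3-hydroxy-6-methylhepta-1,5-dien-2-yl)-4,6-dimethoxy-5-methylphenol | C=C(c1cc(OC)c(C)c(OC)c1O)[C@@H](CC=C(C)C)O
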